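Assumption: the target has no stereocentre and no stereogenic double bond, so it is achiral and no stereocontrol is needed.

**Retrosynthetic overview**
- 1-Bromohexadecane (1) and pent-4-ynoic acid (2) supply every carbon except the carboxyl carbon, which comes from CO2.
- Supporting C–C disconnection: hexadecylmagnesium bromide (3) plus pent-4-ynoyl chloride (4) give henicos-1-yn-5-one (5).
- Key C–O disconnection: the O1–C2 bond of the furan, closed by attack of the ketone oxygen of 5 on its alkyne after CO2 capture (through 6 and 7), giving target 8.
- Ring order: the furan is the only ring and is formed in the last step.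

**Step 1**
Reactants: 1 1-bromohexadecane; 2 pent-4-ynoic acid
Product: 5 henicos-1-yn-5-one, via hexadecylmagnesium bromide 3 (not isolated), via pent-4-ynoyl chloride 4 (not isolated)
Conditions: 1 (1.1 equiv), Mg, I2 (cat.), THF, 50 °C; separately 2, (COCl)2, DMF (cat.), CH2Cl2, 0 °C to rt, evaporate; combine with Fe(acac)3 (3 mol%), THF, −78 °C, 15 min; aq. NH4Cl
Reagents that add atoms: none
Why: Iron-catalysed acyl cross-coupling of a Grignard reagent with an acid chloride (Kochi–Fürstner type) is complete within minutes at −78 °C, which is faster than deprotonation of the terminal alkyne or a second addition to the new ketone.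

**Step 2**
Reactants: 5 henicos-1-yn-5-one
Product: 8 (5-hexadecylfuran-2-yl)acetic acid, via cesium 6-oxodocos-2-ynoate 6 (not isolated), via cesium (2Z)-2-(5-hexadecylfuran-2(3H)-ylidene)acetate 7 (not isolated)
Conditions: AgI (5 mol%), Cs2CO3 (2.0 equiv), CO2 (2 atm), DMF, 50 °C, 12 h, then 80 °C, 8 h; then 1 M HCl, rt, 1 h
Reagents that add atoms: carbon dioxide, O=C=O
Why: Proposed new method: monovalent silver with Cs2CO3 turns the terminal alkyne into a silver acetylide that inserts CO2 to give ynoate 6 (the known silver-catalysed C–H carboxylation of terminal alkynes), the same silver then acts as a π-acid on the carboxylate-bound triple bond so that the ketone oxygen adds 5-exo-dig to the β-carbon (the furan C–O bond), loss of an α-proton and protodeargentation give ylidene 7, and its acid-promoted 1,3-hydrogen shift to the aromatic furan makes the otherwise reversible CO2 capture irreversible and delivers the free acid directly; the closest known reaction types are the π-acid-catalysed cycloisomerisation of 4-yn-1-ones to 2-methylfurans and the PdI2-catalysed oxidative cyclisation–alkoxycarbonylation of 4-yn-1-ones with CO, of which this is a redox-neutral CO2 counterpart.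

**Compound list**
1 | 1-bromohexadecane | CCCCCCCCCCCCCCCCBr | starting material
2 | pent-4-ynoic acid | C#CCCC(=O)O | starting material
3 | hexadecylmagnesium bromide | CCCCCCCCCCCCCCCC[Mg]Br | intermediate
4 | pent-4-ynoyl chloride | C#CCCC(=O)Cl | intermediate
5 | henicos-1-yn-5-one | CCCCCCCCCCCCCCCCC(=O)CCC#C | intermediate
6 | cesium 6-oxodocos-2-ynoate | CCCCCCCCCCCCCCCCC(=O)CCC#CC(=O)[O-].[Cs+] | intermediate
7 | cesium (2Z)-2-(5-hexadecylfuran-2(3H)-ylidene)acetate (Z expected from anti addition; either isomer aromatises) | CCCCCCCCCCCCCCCCC1=CC/C(=C/C(=O)[O-])O1.[Cs+] | intermediate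
8 | (5-hexadecylfuran-2-yl)acetic acid | CCCCCCCCCCCCCCCCc1ccc(CC(=O)O)o1 | target

**Totals**
Total step count: 2. Longest linear sequence: 2 steps (1 or 2 → 5 → 8).

**Steps most likely to fail**
The route has only two steps, so both are ranked and there is no third.

1. Step 2 (the proposed new step) is the most likely to fail. Possible failure modes:
- The ketone may cyclise onto the alkyne before CO2 is captured, giving the CO2-free 2-methylfuran.
- The ketone α-carbon may be carboxylated and then lactonise onto the alkyne; the weak base and low CO2 pressure are chosen to disfavour this.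
- Ynoate 6 may lose CO2 again at 80 °C.
- Ylidene 7 may be hydrolysed to a β-keto acid during acidic work-up and decarboxylate.

The fallback uses known chemistry and sets out from 5. Oxidative cyclisation–methoxycarbonylation (PdI2 1 mol%, KI 10 mol%, CO/air 4:1 at about 30 atm, MeOH, 65 °C; divalent palladium activates the alkyne, methanol adds to the ketone and the hemiketal oxygen closes the ring) gives methyl (2E)-2-(5-hexadecyl-5-methoxyoxolan-2-ylidene)acetate F2 as a racemate. Catalytic TsOH in CH2Cl2 at rt eliminates methanol and aromatises it to methyl (5-hexadecylfuran-2-yl)acetate F3. LiOH in THF/H2O followed by HCl then returns to the route at 8. The ring is still closed through the same C–O bond, at the cost of two more steps.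

2. Step 1 is the second risk. The Grignard reagent may deprotonate the alkyne or add twice, and the crude acid chloride 4 is volatile and may carry HCl. The fallback sets out from 2. CDI and N,O-dimethylhydroxylamine hydrochloride in CH2Cl2 at rt give the isolable N-methoxy-N-methylpent-4-ynamide F1. Treating F1 with 3 (2.2 equiv, THF, 0 °C, then aq. NH4Cl) acylates through a stable chelated tetrahedral intermediate instead of a catalytic cross-coupling. Any acetylide formed is simply reprotonated on work-up, and the fallback returns to the route at 5.

**Further compounds**
F1 | step 1 | N-methoxy-N-methylpent-4-ynamide | C#CCCC(=O)N(C)OC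
F2 | step 2 | methyl (2E)-2-(5-hexadecyl-5-methoxyoxolan-2-ylidene)acetate (racemic) | CCCCCCCCCCCCCCCCC1(OC)CC/C(=C\C(=O)OC)O1
F3 | step 2 | methyl (5-hexadecylfuran-2-yl)acetate | CCCCCCCCCCCCCCCCc1ccc(CC(=O)OC)o1
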